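**Assumption:** catalysts, ligands and bases that leave no atoms in a product are not numbered. The chiral thiol in step 5 is used in whichever enantiomeric form delivers the (S) product, to be fixed by screening. The target stereocentre is (S) (CIP order: C(CH3)2OH > CH2O-acyl > indol-3-yl > H).

## Retrosynthetic overview

1. The ester C–O bond and the lone stereocentre are disconnected together: linoleic acid adds anti-Markovnikov and enantioselectively across a 1,1-disubstituted 3-vinylindole (8).
2. Alkene 8 comes from a Suzuki coupling of 3-iodo-6-prenylindole (4) with α-borylated allylic alcohol 7.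
3. Iodide 4 comes from 6-bromoindole by linear-selective prenyl Suzuki coupling, then C3 iodination; 7 comes from 2-methylbut-3-yn-2-ol by α-selective protoboration.
4. No ring is formed: the indole bicycle is bought intact. No protecting groups are used.

## Route

**Step 1**
Reactants: 1 6-bromo-1H-indole; 2 prenylboronic acid pinacol ester
Product: 3 6-(3-methylbut-2-en-1-yl)-1H-indole
Conditions: Pd(OAc)2 (2 mol %), t-BuXPhos (4 mol %), aq K3PO4 (3 equiv), THF, 40 °C
Reagents that add atoms: none
Why: Suzuki–Miyaura coupling of an allylboronate with an aryl bromide, in which a bulky biarylphosphine lets the σ-allyl-Pd equilibrate to the less hindered terminus before reductive elimination, giving the linear (α) prenyl arene; the free N–H is tolerated.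

**Step 2**
Reactants: 3 6-(3-methylbut-2-en-1-yl)-1H-indole
Product: 4 3-iodo-6-(3-methylbut-2-en-1-yl)-1H-indole
Conditions: I2 (1.02 equiv), KOH (2.5 equiv), DMF, 0 °C to rt, 30 min; used at once, kept from light
Reagents that add atoms: iodine, II
Why: Electrophilic aromatic iodination of the indolyl anion at C3 is far faster than any reaction of I2 with the trisubstituted prenyl alkene.

**Step 3**
Reactants: 5 2-methylbut-3-yn-2-ol; 6 bis(pinacolato)diboron
Product: 7 2-methyl-3-(4,4,5,5-tetramethyl-1,3,2-dioxaborolan-2-yl)but-3-en-2-ol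
Conditions: SIPrCuCl (5 mol %), NaOt-Bu (10 mol %), MeOH (2 equiv), THF, −15 °C to rt
Reagents that add atoms: none
Why: Copper-catalysed protoboration of a terminal propargylic alcohol, where an N-aryl NHC–Cu–Bpin species adds with boron at the internal carbon and methanol protonates the alkenyl copper, giving the α-vinylboronate.

**Step 4**
Reactants: 4 3-iodo-6-(3-methylbut-2-en-1-yl)-1H-indole; 7 2-methyl-3-(4,4,5,5-tetramethyl-1,3,2-dioxaborolan-2-yl)but-3-en-2-ol
Product: 8 2-methyl-3-[6-(3-methylbut-2-en-1-yl)-1H-indol-3-yl]but-3-en-2-ol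
Conditions: XPhos Pd G2 (3 mol %), K3PO4 (2 equiv), dioxane/H2O 4:1, 60 °C; purify on Et3N-deactivated silica
Reagents that add atoms: none
Why: Suzuki–Miyaura coupling of an unprotected 3-iodoindole with a 1,1-disubstituted alkenyl boronate under a biarylphosphine precatalyst that tolerates free N–H azoles and the free tertiary alcohol.

**Step 5**
Reactants: 8 2-methyl-3-[6-(3-methylbut-2-en-1-yl)-1H-indol-3-yl]but-3-en-2-ol; 9 linoleic acid
Product: 10 (2S)-3-hydroxy-3-methyl-2-[6-(3-methylbut-2-en-1-yl)-1H-indol-3-yl]butyl (9Z,12Z)-octadeca-9,12-dienoate (CNP0180241.1)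
Conditions: [Ir(dF(CF3)ppy)2(dtbbpy)]PF6 (1 mol %), chiral Cys-containing β-turn tetrapeptide thiol (20 mol %), 2,6-lutidine (10 mol %), acid in excess (3 equiv), degassed DCE, 450 nm LED, 0 °C, Ar, slow addition of the alkene
Reagents that add atoms: none
Why: Proposed new method: catalytic enantioselective anti-Markovnikov hydroacyloxylation of a 1,1-disubstituted vinylindole, a pure addition in which the O–H of the acid adds across the C=C so that all atoms of both partners end up in the product; the mild photo-oxidant (E* about +1.2 V) oxidises only the electron-rich 3-vinylindole (not the prenyl or skipped-diene alkenes) to its radical cation, linoleic acid adds at the terminal CH2 to give the aromatic-retaining tertiary α-indolyl radical, and the peptide thiol, hydrogen-bonded to the tertiary OH and indole N–H, delivers H to one face to set the (S) centre before the thiyl radical is reduced by Ir(II) and reprotonated; the closest known reaction type is the racemic acridinium/thiol photoredox anti-Markovnikov addition of carboxylic acids to styrenes, combined with peptide-thiol enantioselective hydrogen-atom transfer.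

## Compound list

1 | 6-bromo-1H-indole | Brc1ccc2cc[nH]c2c1 | starting material
2 | prenylboronic acid pinacol ester | CC(C)=CCB1OC(C)(C)C(C)(C)O1 | starting material
3 | 6-(3-methylbut-2-en-1-yl)-1H-indole | CC(C)=CCc1ccc2cc[nH]c2c1 | intermediate
4 | 3-iodo-6-(3-methylbut-2-en-1-yl)-1H-indole | CC(C)=CCc1ccc2c(I)c[nH]c2c1 | intermediate
5 | 2-methylbut-3-yn-2-ol | CC(C)(O)C#C | starting material
6 | bis(pinacolato)diboron | CC1(C)OB(OC1(C)C)B1OC(C)(C)C(C)(C)O1 | starting material
7 | 2-methyl-3-(4,4,5,5-tetramethyl-1,3,2-dioxaborolan-2-yl)but-3-en-2-ol | C=C(B1OC(C)(C)C(C)(C)O1)C(C)(C)O | intermediate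
8 | 2-methyl-3-[6-(3-methylbut-2-en-1-yl)-1H-indol-3-yl]but-3-en-2-ol | C=C(c1c[nH]c2cc(CC=C(C)C)ccc12)C(C)(C)O | intermediate
9 | linoleic acid | CCCCC/C=C\C/C=C\CCCCCCCC(=O)O | starting material
10 | (2S)-3-hydroxy-3-methyl-2-[6-(3-methylbut-2-en-1-yl)-1H-indol-3-yl]butyl (9Z,12Z)-octadeca-9,12-dienoate | CCCCC/C=C\C/C=C\CCCCCCCC(=O)OC[C@H](c1c[nH]c2cc(CC=C(C)C)ccc12)C(C)(C)O | target

## Summary

Total step count: 5. Longest linear sequence: 4 (steps 1, 2, 4, 5).

**Three steps most likely to fail**

Step 5 (the proposed new step). The risks are low enantioselectivity in the hydrogen-atom transfer, radical-cation dimerisation of 8, and thiyl-radical Z/E scrambling of the linoleate diene. The fallback uses known chemistry, sets out from 8 and keeps linoleic acid away from radicals. Copper-catalysed enantioselective protoboration of the 1,1-disubstituted aryl alkene (chiral NHC–CuCl, NaOt-Bu, B2pin2 6, MeOH, THF) gives (3R)-2-methyl-3-[6-(3-methylbut-2-en-1-yl)-1H-indol-3-yl]-4-(4,4,5,5-tetramethyl-1,3,2-dioxaborolan-2-yl)butan-2-ol F1. Oxidation with NaBO3·4H2O in THF/H2O gives (2S)-3-methyl-2-[6-(3-methylbut-2-en-1-yl)-1H-indol-3-yl]butane-1,3-diol F2. Acylation of the primary hydroxyl with 9 (EDC·HCl, catalytic DMAP, CH2Cl2, 0 °C, or Novozym 435) leaves the tertiary alcohol untouched and returns to the route at 10.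

Step 4. The unprotected 3-iodoindole 4 may deiodinate or decompose before it couples. The fallback sets out from 4 with a protecting-group strategy. Boc2O/DMAP in MeCN gives tert-butyl 3-iodo-6-(3-methylbut-2-en-1-yl)-1H-indole-1-carboxylate F3, which is bench-stable. Suzuki coupling with 7 (Pd(dppf)Cl2, K3PO4, dioxane/H2O) gives tert-butyl 3-(3-hydroxy-3-methylbut-1-en-2-yl)-6-(3-methylbut-2-en-1-yl)-1H-indole-1-carboxylate F4. Removal of the N-Boc group with K2CO3 in MeOH at 50 °C returns to the route at 8.

Step 3. The hindered tertiary propargylic alcohol may erode α-selectivity in the protoboration. The fallback sets out from 5 and replaces the boronate by a stannane. Molybdenum-catalysed hydrostannation (Mo(CO)3(CNt-Bu)3, Bu3SnH, THF, 55 °C) is reliably α-selective for propargylic alcohols and gives 2-methyl-3-(tributylstannyl)but-3-en-2-ol F5. Stille coupling of this with 4 (Pd(PPh3)4, CuI, DMF, 50 °C) bypasses 7 and returns to the route at 8.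

## Further compounds

F1 | step 5 | (3R)-2-methyl-3-[6-(3-methylbut-2-en-1-yl)-1H-indol-3-yl]-4-(4,4,5,5-tetramethyl-1,3,2-dioxaborolan-2-yl)butan-2-ol | CC1(C)OB(C[C@H](c2c[nH]c3cc(CC=C(C)C)ccc23)C(C)(C)O)OC1(C)C
F2 | step 5 | (2S)-3-methyl-2-[6-(3-methylbut-2-en-1-yl)-1H-indol-3-yl]butane-1,3-diol | OC[C@H](c1c[nH]c2cc(CC=C(C)C)ccc12)C(C)(C)O
F3 | step 4 | tert-butyl 3-iodo-6-(3-methylbut-2-en-1-yl)-1H-indole-1-carboxylate | CC(C)=CCc1ccc2c(I)cn(C(=O)OC(C)(C)C)c2c1
F4 | step 4 | tert-butyl 3-(3-hydroxy-3-methylbut-1-en-2-yl)-6-(3-methylbut-2-en-1-yl)-1H-indole-1-carboxylate | C=C(c1cn(C(=O)OC(C)(C)C)c2cc(CC=C(C)C)ccc12)C(C)(C)O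
F5 | step 3 | 2-methyl-3-(tributylstannyl)but-3-en-2-ol | C=C([Sn](CCCC)(CCCC)CCCC)C(C)(C)O
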